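**Plan**

- Retrosynthesis: first the two C(=O)–C(OH) bonds joining each enone carbonyl to the central ring are cut (twofold benzoin disconnection), leaving a trans-dispiro bis(oxolane) cyclohexane-1,2,4,5-tetraone with two enal arms. Then in each oxolane the O–CH2 and CH2–C(spiro) bonds are cut, giving formaldehyde and a flat 3,6-dialkenyl-2,5-dihydroxy-1,4-benzoquinone. Last, the two ring–alkenyl bonds are cut to a dibromotetramethoxybenzene and a tetrasubstituted alkenyl iodide made from 2-butyne-1,4-diol, MeMgBr and iodine.
- Enabling feature: the central six-membered ring carries oxygen on four carbons in the pattern of 2,5-dihydroxy-1,4-benzoquinone, and its two other carbons are the quaternary spiro atoms of the two oxolanes (each ring C(spiro)–CH2–O–CH2–C(alkene)). Both spiro atoms can therefore arise by C-alkylation of the two enol carbons of that quinone.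
- Forward order: the alkene is built and joined twice to the arene, the arene is oxidised to the dihydroxyquinone (central ring), both oxolanes close together in step 9, and both bridged cyclohexenone rings close together in step 12.
- Stereochemistry: the alkene geometry comes from the anti-carbomagnesiation and is carried through retentive metalation and coupling. The trans pair of spiro centres is set in step 9, and each carbinol centre is fixed by its tether in step 12.

Key step: step 9

Remark: the target SMILES encodes the centrosymmetric (meso) diastereomer, so the compound is achiral and only relative configuration has to be controlled.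

**Route**

Step 1
Reactants: 1 2-butyne-1,4-diol
Product: 2 4-(tert-butyldimethylsilyloxy)but-2-yn-1-ol
Conditions: NaH (1.0 equiv), THF, 0 °C; TBSCl (1.0 equiv), 0 °C → rt; diol in threefold excess
Reagents that add atoms: tert-butyldimethylsilyl chloride, CC(C)(C)[Si](C)(C)Cl
Why: Monosilylation of a symmetric diol through its sparingly soluble monosodium alkoxide (O-silylation) should stop at the mono-ether, and the excess diol is removed by aqueous washing.

Step 2
Reactants: 2 4-(tert-butyldimethylsilyloxy)but-2-yn-1-ol
Product: 4 (Z)-4-(tert-butyldimethylsilyloxy)-3-iodo-2-methylbut-2-en-1-ol, via oxamagnesacycle 3 (not isolated)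
Conditions: MeMgBr (3.5 equiv), CuI (15 mol%), THF, −20 °C → rt; then I2, −40 → 0 °C
Reagents that add atoms: methylmagnesium bromide, C[Mg]Br; iodine, II
Why: Alkoxide-directed, CuI-catalysed anti-carbomagnesiation of a propargylic alcohol places methyl on the carbon next to CH2O–Mg and magnesium on the distal carbon in a five-membered chelate, and iodinolysis with retention gives the tetrasubstituted alkene with iodine cis to CH2OH, the bulky silyl ether in THF disfavouring β-elimination to an allene.

Step 3
Reactants: 4 (Z)-4-(tert-butyldimethylsilyloxy)-3-iodo-2-methylbut-2-en-1-ol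
Product: 5 (Z)-1-(tert-butyldimethylsilyloxy)-4-(tert-butyldiphenylsilyloxy)-2-iodo-3-methylbut-2-ene
Conditions: TBDPSCl, imidazole, CH2Cl2, 0 °C → rt
Reagents that add atoms: tert-butyldiphenylsilyl chloride, CC(C)(C)[Si](Cl)(c1ccccc1)c1ccccc1
Why: Imidazole-promoted silylation of the primary allylic alcohol caps the hydroxyl on the methyl-bearing carbon, which the carbomagnesiation leaves free but which must stay masked through step 9, with the acid-robust TBDPS group, while the TBS ether on the other oxygen remains selectively removable.

Step 4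
Reactants: 6 1,2,4,5-tetramethoxybenzene
Product: 7 1,4-dibromo-2,3,5,6-tetramethoxybenzene
Conditions: N-bromosuccinimide (2.1 equiv), MeCN, 0 °C → rt, dark
Reagents that add atoms: N-bromosuccinimide, O=C1CCC(=O)N1Br
Why: Electrophilic aromatic bromination can only occur at the two free positions, each ortho to two methoxy groups, so twofold substitution is unambiguous.

Step 5
Reactants: 5 (Z)-1-(tert-butyldimethylsilyloxy)-4-(tert-butyldiphenylsilyloxy)-2-iodo-3-methylbut-2-ene (2.6 equiv); 7 1,4-dibromo-2,3,5,6-tetramethoxybenzene
Product: 10 1,4-bis[(2E)-1-(tert-butyldimethylsilyloxy)-4-(tert-butyldiphenylsilyloxy)-3-methylbut-2-en-2-yl]-2,3,5,6-tetramethoxybenzene, via alkenyllithium 8 (not isolated), via alkenylzinc chloride 9 (not isolated)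
Conditions: 5, t-BuLi (2 equiv per iodide), Et2O, −78 °C; ZnCl2 (THF), −78 °C → rt; then 7, Pd(P(t-Bu)3)2 (8 mol%), THF/NMP, 70 °C
Reagents that add atoms: none
Why: Retentive iodine–lithium exchange in cold Et2O (conditions that hold back a 1,4 oxygen-to-carbon silyl shift), immediate transmetalation to zinc and a twofold Negishi coupling with the bulky electron-rich Pd(P(t-Bu)3)2 catalyst, a system known to join di-ortho-substituted aryl halides to hindered organozinc reagents, should give the bis-alkenyl arene with the alkene geometry retained.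

Step 6
Reactants: 10 1,4-bis[(2E)-1-(tert-butyldimethylsilyloxy)-4-(tert-butyldiphenylsilyloxy)-3-methylbut-2-en-2-yl]-2,3,5,6-tetramethoxybenzene
Product: 11 1,4-bis[(2E)-4-(tert-butyldiphenylsilyloxy)-1-hydroxy-3-methylbut-2-en-2-yl]-2,3,5,6-tetramethoxybenzene
Conditions: (1S)-(+)-10-camphorsulfonic acid (0.2 equiv), MeOH/CH2Cl2 (1:1), 0 °C
Reagents that add atoms: none
Why: Acid-catalysed methanolysis (selective desilylation) cleaves a primary TBS ether far faster than a primary TBDPS ether, so only the hydroxyl geminal to the arene is released.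

Step 7
Reactants: 11 1,4-bis[(2E)-4-(tert-butyldiphenylsilyloxy)-1-hydroxy-3-methylbut-2-en-2-yl]-2,3,5,6-tetramethoxybenzene
Product: 12 2,5-dimethoxy-3,6-bis[(2E)-4-(tert-butyldiphenylsilyloxy)-1-hydroxy-3-methylbut-2-en-2-yl]-1,4-benzoquinone
Conditions: (NH4)2Ce(NO3)6 (2.5 equiv), MeCN/H2O (4:1), 0 °C, 15 min
Reagents that add atoms: water, O
Why: Oxidative demethylation of a para-dimethoxyarene by tetravalent cerium converts 1,2,4,5-tetramethoxybenzenes into 2,5-dimethoxy-1,4-benzoquinones within minutes at 0 °C, a window in which silyl ethers, allylic alcohols and the electron-poor tetrasubstituted alkenes should survive.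

Step 8
Reactants: 12 2,5-dimethoxy-3,6-bis[(2E)-4-(tert-butyldiphenylsilyloxy)-1-hydroxy-3-methylbut-2-en-2-yl]-1,4-benzoquinone
Product: 13 2,5-dihydroxy-3,6-bis[(2E)-4-(tert-butyldiphenylsilyloxy)-1-hydroxy-3-methylbut-2-en-2-yl]-1,4-benzoquinone
Conditions: NaOH (1 M aq, 6 equiv), THF/MeOH, rt; then 1 M HCl to pH 2–3, 0 °C; used without storage
Reagents that add atoms: sodium hydroxide, [Na+].[OH-]
Why: Hydrolysis of the two vinylogous methyl esters by addition–elimination of hydroxide is driven by formation of the doubly deprotonated vinylogous acid, into which any cyclic vinylogous ester formed by the neighbouring alkoxide is also opened, and gentle acidification then frees the dihydroxyquinone.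

Step 9
Reactants: 13 2,5-dihydroxy-3,6-bis[(2E)-4-(tert-butyldiphenylsilyloxy)-1-hydroxy-3-methylbut-2-en-2-yl]-1,4-benzoquinone; 14 formaldehyde (from paraformaldehyde)
Product: 16 trans-(4E,12E)-4,12-bis[1-(tert-butyldiphenylsilyloxy)propan-2-ylidene]-2,10-dioxadispiro[4.2.4.2]tetradecane-6,7,13,14-tetraone, via bis-hemiformal 15 (not isolated)
Conditions: (CH2O)n (10 equiv CH2O), CH2Cl2, rt, 30 min; then CF3CO2H (6 equiv), 0 °C → rt; trans isomer collected by crystallisation
Reagents that add atoms: formaldehyde (14), C=O
Why: Proposed new method: each primary allylic alcohol of 13 forms a hemiformal with formaldehyde (15), CF3CO2H ionises it to an O-alkyl oxocarbenium ion, and the enol carbon of the vinylogous acid that already bears the alkenyl group attacks it from the face over which the twisted side chain holds the cation, so the enol becomes a ketone and a quaternary spiro carbon is formed; the second vinylogous acid unit reacts likewise and leaves a non-enolisable tetraone. The closest known reaction types are the oxa-Pictet–Spengler cyclisation and the Mannich- or Prins-type C-alkylation of 2-hydroxy-1,4-quinones by aldehyde-derived cations, here required at a substituted carbon, where the alkenyl substituent also rules out the usual dehydration to a quinone methide. Each oxolane closes in the 5-endo-trig sense with respect to the C=O+ bond (exo with respect to the enol C=C), the mode of Prins-type oxolane syntheses. The two spiro carbons are the only new stereogenic units and the trans arrangement is needed; it should be favoured kinetically because the silyloxy-bearing arm of the first spiro ring lies over one face of the six-membered ring and pushes the arm of the second alkenyl group to the opposite face, and thermodynamically because acid-reversible C-alkylation (retro-Mannich type) lets the centrosymmetric isomer crystallise. Selectivity for the five-membered ring is secured by the TBDPS ether, which keeps the other allylic oxygen (it would close a six-membered ring) out of play and resists CF3CO2H, and the alkene geometry from step 2 is untouched.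

Step 10
Reactants: 16 trans-(4E,12E)-4,12-bis[1-(tert-butyldiphenylsilyloxy)propan-2-ylidene]-2,10-dioxadispiro[4.2.4.2]tetradecane-6,7,13,14-tetraone
Product: 17 trans-(4E,12E)-4,12-bis(1-hydroxypropan-2-ylidene)-2,10-dioxadispiro[4.2.4.2]tetradecane-6,7,13,14-tetraone
Conditions: HF·pyridine, pyridine/THF, 0 °C → rt
Reagents that add atoms: none
Why: Fluoride-mediated desilylation under buffered acidic conditions is chosen because basic fluoride would expose the non-enolisable tetraone to benzilic-acid or retro-Claisen cleavage, and the diol may rest as a hemiketal that reopens in the next step.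

Step 11
Reactants: 17 trans-(4E,12E)-4,12-bis(1-hydroxypropan-2-ylidene)-2,10-dioxadispiro[4.2.4.2]tetradecane-6,7,13,14-tetraone
Product: 18 trans-(4E,12E)-4,12-bis(1-oxopropan-2-ylidene)-2,10-dioxadispiro[4.2.4.2]tetradecane-6,7,13,14-tetraone
Conditions: Dess–Martin periodinane (3 equiv), CH2Cl2, 0 °C → rt
Reagents that add atoms: none
Why: Dess–Martin oxidation takes primary allylic alcohols to enals under near-neutral conditions without over-oxidation or isomerisation of the tetrasubstituted alkene.

Step 12
Reactants: 18 trans-(4E,12E)-4,12-bis(1-oxopropan-2-ylidene)-2,10-dioxadispiro[4.2.4.2]tetradecane-6,7,13,14-tetraone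
Product: 19 CNP0299498.2 (centrosymmetric pentacyclic bis-α-ketol)
Conditions: 2-mesityl-6,7-dihydro-5H-pyrrolo[2,1-c][1,2,4]triazol-2-ium chloride (20 mol%), Et3N (20 mol%), THF, rt → 40 °C
Reagents that add atoms: none
Why: In this intramolecular crossed aldehyde–ketone benzoin reaction under N-heterocyclic carbene catalysis, the acyl-anion equivalent of each enal (homoenolate paths are closed because the β-carbon is fully substituted and in a ring) adds 6-exo-trig to the farther carbonyl of the neighbouring 1,2-dione on the only face its tether can reach, which sets each tertiary carbinol relative to its spiro centre, and the reversibility of the addition should drain the material into the twin bicyclo[3.3.1] bridges on a chair-shaped central ring.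

**Compound list**

1 | 2-butyne-1,4-diol | OCC#CCO | starting material
2 | 4-(tert-butyldimethylsilyloxy)but-2-yn-1-ol | OCC#CCO[Si](C)(C)C(C)(C)C | intermediate
3 | 3-[(tert-butyldimethylsilyloxy)methyl]-4-methyl-2,5-dihydro-1,2-oxamagnesole (cyclic alkenylmagnesium alkoxide) | CC1=C(CO[Si](C)(C)C(C)(C)C)[Mg]OC1 | intermediate (not isolated)
4 | (Z)-4-(tert-butyldimethylsilyloxy)-3-iodo-2-methylbut-2-en-1-ol (iodine cis to CH2OH) | OC/C(C)=C(\I)CO[Si](C)(C)C(C)(C)C | intermediate
5 | (Z)-1-(tert-butyldimethylsilyloxy)-4-(tert-butyldiphenylsilyloxy)-2-iodo-3-methylbut-2-ene (iodine cis to CH2OTBDPS) | CC(C)(C)[Si](c1ccccc1)(c1ccccc1)OC/C(C)=C(\I)CO[Si](C)(C)C(C)(C)C | intermediate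
6 | 1,2,4,5-tetramethoxybenzene | COc1cc(OC)c(OC)cc1OC | starting material
7 | 1,4-dibromo-2,3,5,6-tetramethoxybenzene | COc1c(OC)c(Br)c(OC)c(OC)c1Br | intermediate
8 | [(E)-1-(tert-butyldimethylsilyloxy)-4-(tert-butyldiphenylsilyloxy)-3-methylbut-2-en-2-yl]lithium (lithium cis to CH2OTBDPS) | CC(C)(C)[Si](c1ccccc1)(c1ccccc1)OC/C(C)=C(\[Li])CO[Si](C)(C)C(C)(C)C | intermediate (not isolated)
9 | [(Z)-1-(tert-butyldimethylsilyloxy)-4-(tert-butyldiphenylsilyloxy)-3-methylbut-2-en-2-yl]zinc chloride (zinc cis to CH2OTBDPS) | CC(C)(C)[Si](c1ccccc1)(c1ccccc1)OC/C(C)=C(\[Zn]Cl)CO[Si](C)(C)C(C)(C)C | intermediate (not isolated)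
10 | 1,4-bis[(2E)-1-(tert-butyldimethylsilyloxy)-4-(tert-butyldiphenylsilyloxy)-3-methylbut-2-en-2-yl]-2,3,5,6-tetramethoxybenzene (arene cis to CH2OTBDPS) | COc1c(OC)c(/C(CO[Si](C)(C)C(C)(C)C)=C(C)\CO[Si](c2ccccc2)(c3ccccc3)C(C)(C)C)c(OC)c(OC)c1/C(CO[Si](C)(C)C(C)(C)C)=C(C)\CO[Si](c2ccccc2)(c3ccccc3)C(C)(C)C | intermediate
11 | 1,4-bis[(2E)-4-(tert-butyldiphenylsilyloxy)-1-hydroxy-3-methylbut-2-en-2-yl]-2,3,5,6-tetramethoxybenzene | COc1c(OC)c(/C(CO)=C(C)\CO[Si](c2ccccc2)(c3ccccc3)C(C)(C)C)c(OC)c(OC)c1/C(CO)=C(C)\CO[Si](c2ccccc2)(c3ccccc3)C(C)(C)C | intermediate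
12 | 2,5-dimethoxy-3,6-bis[(2E)-4-(tert-butyldiphenylsilyloxy)-1-hydroxy-3-methylbut-2-en-2-yl]-1,4-benzoquinone | COC1=C(/C(CO)=C(C)\CO[Si](c2ccccc2)(c3ccccc3)C(C)(C)C)C(=O)C(OC)=C(/C(CO)=C(C)\CO[Si](c2ccccc2)(c3ccccc3)C(C)(C)C)C1=O | intermediate
13 | 2,5-dihydroxy-3,6-bis[(2E)-4-(tert-butyldiphenylsilyloxy)-1-hydroxy-3-methylbut-2-en-2-yl]-1,4-benzoquinone (quinone carbon cis to CH2OTBDPS) | OC1=C(/C(CO)=C(C)\CO[Si](c2ccccc2)(c3ccccc3)C(C)(C)C)C(=O)C(O)=C(/C(CO)=C(C)\CO[Si](c2ccccc2)(c3ccccc3)C(C)(C)C)C1=O | intermediate
14 | formaldehyde (from paraformaldehyde) | C=O | starting material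
15 | bis-hemiformal of 13 (each allylic CH2OH converted to CH2OCH2OH) | OC1=C(/C(COCO)=C(C)\CO[Si](c2ccccc2)(c3ccccc3)C(C)(C)C)C(=O)C(O)=C(/C(COCO)=C(C)\CO[Si](c2ccccc2)(c3ccccc3)C(C)(C)C)C1=O | intermediate (not isolated)
16 | trans-(4E,12E)-4,12-bis[1-(tert-butyldiphenylsilyloxy)propan-2-ylidene]-2,10-dioxadispiro[4.2.4.2]tetradecane-6,7,13,14-tetraone (alkylidene carbons C4 and C12 on opposite faces of the central ring; centrosymmetric) | CC(C)(C)[Si](c4ccccc4)(c5ccccc5)OC/C(C)=C1/COC[C@]12C(=O)C(=O)[C@]3(COC/C3=C(C)/CO[Si](c4ccccc4)(c5ccccc5)C(C)(C)C)C(=O)C2=O | intermediate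
17 | trans-(4E,12E)-4,12-bis(1-hydroxypropan-2-ylidene)-2,10-dioxadispiro[4.2.4.2]tetradecane-6,7,13,14-tetraone | OC/C(C)=C1/COC[C@]12C(=O)C(=O)[C@]3(COC/C3=C(C)/CO)C(=O)C2=O | intermediate
18 | trans-(4E,12E)-4,12-bis(1-oxopropan-2-ylidene)-2,10-dioxadispiro[4.2.4.2]tetradecane-6,7,13,14-tetraone | O=C/C(C)=C1/COC[C@]12C(=O)C(=O)[C@]3(COC/C3=C(C)/C=O)C(=O)C2=O | intermediate
19 | CNP0299498.2: centrosymmetric pentacycle in which each enone carbonyl is bonded to the hydroxyl-bearing ring carbon two positions from its own spiro atom, the two bicyclo[3.3.1] bridges lying on opposite faces of the central ring | CC1=C2COC[C@]23C(=O)[C@](O)(C1=O)[C@@]12COCC1=C(C)C(=O)[C@]3(O)C2=O | target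

**Step count and risks**

Total step count: 12. Longest linear sequence: 11 steps (steps 1–3 and 5–12 from 2-butyne-1,4-diol; step 4 is the side branch).

Steps most likely to fail:

1. Step 9 (proposed new method). Several processes may divert it:
   - The oxocarbenium ion may be captured at the enol oxygen instead of the substituted enol carbon.
   - The free allylic alcohol may condense onto the vinylogous acid (cyclodehydration toward a fused furan).
   - The acid may strip the silyl ether so that the second arm competes.
   - The trans/cis selectivity at the two spiro centres may be poor.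

   The fallback uses known chemistry, sets out from 13 and returns at 16. Tollens-type aldol hydroxymethylation of both enol carbons (aqueous formaldehyde, NaHCO3, THF) uses the doubly deprotonated vinylogous acid as the carbon nucleophile, with no acid present. It should give trans-3,6-bis(hydroxymethyl)-3,6-bis[(2E)-4-(tert-butyldiphenylsilyloxy)-1-hydroxy-3-methylbut-2-en-2-yl]cyclohexane-1,2,4,5-tetraone F1. Mitsunobu cyclodehydration of each 1,4-diol (PPh3, diisopropyl azodicarboxylate, THF) then closes the two oxolanes by ether formation at the primary allylic carbon.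

2. Step 12. The acyl-anion equivalent may close onto the nearer carbonyl of each 1,2-dione (five-membered ring) instead of the farther one, and the base may degrade the tetraone. The fallback sets out from 18 and returns at 19. The carbene-catalysed cyclisation is stopped at the kinetic product, the centrosymmetric bis-ketol closed onto the nearer carbonyls (two spiro-fused 3-oxabicyclo[3.3.0]octenone units) F2. This is then ring-expanded by an α-ketol rearrangement (Al(OC(CH3)3)3, toluene, 80 °C). The suprafacial 1,2-acyl shift moves each enone carbonyl from its carbinol carbon to the adjacent ring ketone on the same face, which is the connectivity and configuration of 19.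

3. Step 5. The twofold coupling may stall after the first alkenyl group at the bromide flanked by two methoxy groups, and the alkenyllithium may undergo protonation or a 1,4 oxygen-to-carbon silyl shift before zinc takes over. The fallback sets out from 6 and 5 and returns at 10, with the polarity reversed and the two couplings run one after the other. Lithiation of 6 between two methoxy groups (n-BuLi, THF, 0 °C), transmetalation with ZnCl2 and Negishi coupling with 5 (Pd(P(t-Bu)3)2) should give 1-[(2E)-1-(tert-butyldimethylsilyloxy)-4-(tert-butyldiphenylsilyloxy)-3-methylbut-2-en-2-yl]-2,3,5,6-tetramethoxybenzene F3. A second lithiation at the remaining ring position, zincation and coupling with another equivalent of 5 gives 10, with no alkenyllithium and no dibromide involved.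

**Further compounds**

F1 | step 9 | trans-3,6-bis(hydroxymethyl)-3,6-bis[(2E)-4-(tert-butyldiphenylsilyloxy)-1-hydroxy-3-methylbut-2-en-2-yl]cyclohexane-1,2,4,5-tetraone | OC[C@@]1(/C(CO)=C(C)\CO[Si](c2ccccc2)(c3ccccc3)C(C)(C)C)C(=O)C(=O)[C@@](CO)(/C(CO)=C(C)\CO[Si](c2ccccc2)(c3ccccc3)C(C)(C)C)C(=O)C1=O
F2 | step 12 | centrosymmetric bis-ketol from closure onto the nearer carbonyls (each enone carbonyl bonded to the hydroxyl-bearing ring carbon next to its own spiro atom) | CC1=C2COC[C@@]23C(=O)[C@]4(O)C(=O)C(C)=C5COC[C@@]45C(=O)[C@@]3(O)C1=O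
F3 | step 5 | 1-[(2E)-1-(tert-butyldimethylsilyloxy)-4-(tert-butyldiphenylsilyloxy)-3-methylbut-2-en-2-yl]-2,3,5,6-tetramethoxybenzene | COc1cc(OC)c(OC)c(/C(CO[Si](C)(C)C(C)(C)C)=C(C)\CO[Si](c2ccccc2)(c3ccccc3)C(C)(C)C)c1OC
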